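## Retrosynthetic overview

1. Numbering follows the labdane skeleton: ring A = C1–C5 + C10 (C4 carries the gem-dimethyl group), ring B = C5–C10 (C6–O, C7=C8, carboxyl C17 on C8, side chain C11–C12 on C9 leading to the butenolide C13–C16). Late disconnections: C8–C17 (enol triflate carbonylation), C12–C13 (Negishi coupling with intact 3-bromobutenolide), C6–O acyl (esterification).
2. C5–H and C6–OH come together from hydroboration of a C5=C6 alkene, which arises by deconjugative ketalisation of the ring-B enone C8(=O)–C7=C6.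
3. Key disconnection C4–C5: ring A is closed when the tertiary C4 cation (stored as the C4 chloride) is captured by C5, the γ-carbon of the ring-B silyl dienol ether.
4. Enabling feature: the gem-dimethyl carbon C4 of ring A is a latent tertiary cation linked through C3–C2–C1–C10 to C5, and C5 is the γ-position of an enone whose carbonyl carbon C8 later carries the carboxyl group and whose β-carbon C6 later becomes the carbinol carbon.
5. Ring order: ring B is bought (3-methylcyclohex-2-enone; C10 and C9 by asymmetric conjugate addition and enolate alkylation); ring A is closed in step 4, the only and last ring closure of the skeleton; the butenolide is bought as 3-bromofuran-2(5H)-one and attached intact.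

Key step: step 4

## Remarks before the steps

- α/β: β is the face of the angular C10 methyl group. "Decalin" and "Δ7-octalin" names below use the labdane locants defined above.
- Assumption: 3-bromofuran-2(5H)-one, (R)-2-methylbutanoic acid and 5-bromo-2-methylpent-2-ene are purchased.
- C9 is epimerisable whenever C8 is a carbonyl. The step 1 alkylation is expected to give only moderate selectivity at C9. The intermediates between step 1 and step 9 are drawn as the 9β epimer; any 9α material is carried along and converges in step 9.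
- The dioxolane made in step 5 is a temporary protecting ring and is removed in step 9.

## Route

Step 1
Reactants: 1 3-methylcyclohex-2-en-1-one; 2 5-bromo-2-methylpent-2-ene; 3 methyl bromoacetate
Product: 6 methyl 2-[(1R,2R)-2-methyl-2-(4-methylpent-3-en-1-yl)-6-oxocyclohexyl]acetate, via Grignard reagent 4 (not isolated), via magnesium enolate 5 (not isolated)
Conditions: Mg, Et2O, 25 °C (2 to 4); 1, Cu(OTf)2 (3 mol %), C2-symmetric 4,5-diphenylimidazolinium salt as NHC precursor (4 mol %, the enantiomer that gives (R) at C10), Et2O, 0 °C; then 3, DMPU, −20 to 20 °C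
Reagents that add atoms: none
Why: Copper-catalysed asymmetric conjugate addition of the Grignard reagent to the β-methyl enone sets the quaternary C10 centre under ligand control, and the regiodefined magnesium enolate is alkylated in the same flask by the reactive α-bromo ester (three-component coupling), mainly trans to the larger homoprenyl group, which gives the drawn C9 configuration that step 9 later secures.

Step 2
Reactants: 6 methyl 2-[(1R,2R)-2-methyl-2-(4-methylpent-3-en-1-yl)-6-oxocyclohexyl]acetate
Product: 7 methyl 2-[(1R,6S)-6-methyl-6-(4-methylpent-3-en-1-yl)-2-oxocyclohex-3-en-1-yl]acetate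
Conditions: 2-iodoxybenzoic acid (IBX), DMSO, 70 °C
Reagents that add atoms: none
Why: IBX-mediated dehydrogenation of the ketone can only deliver the C8(=O)–C7=C6 enone because the other α-carbon (C9) faces the quaternary C10; no stereocentre is formed and the trisubstituted alkene and the ester are inert.

Step 3
Reactants: 7 methyl 2-[(1R,6S)-6-methyl-6-(4-methylpent-3-en-1-yl)-2-oxocyclohex-3-en-1-yl]acetate
Product: 8 methyl 2-[(1R,6S)-6-(4-chloro-4-methylpentyl)-6-methyl-2-oxocyclohex-3-en-1-yl]acetate
Conditions: HCl (gas), CH2Cl2, −30 °C; NaHCO3 wash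
Reagents that add atoms: hydrogen chloride, Cl
Why: Markovnikov hydrochlorination of the electron-rich trisubstituted alkene stores the future C4 cation as a tertiary chloride, while the enone (any reversible HCl adduct reverts on the base wash) and the ester are unchanged; no stereocentre is formed.

Step 4
Reactants: 8 methyl 2-[(1R,6S)-6-(4-chloro-4-methylpentyl)-6-methyl-2-oxocyclohex-3-en-1-yl]acetate
Product: 10 methyl 2-[(1R,8aS)-5,5,8a-trimethyl-2-oxo-1,2,4a,5,6,7,8,8a-octahydronaphthalen-1-yl]acetate (both C5 epimers), via silyl dienol ether 9 (not isolated)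
Conditions: TBSOTf, Et3N, CH2Cl2, −78 to 0 °C; pentane, filtration, concentration; then TiCl4, CH2Cl2, −78 °C; aqueous NaHCO3
Reagents that add atoms: none
Why: Soft enolisation with TBSOTf/Et3N removes a C5 proton (the γ-position; the α'-proton on C9 is a hindered methine) to give the linear 2-silyloxy-1,3-diene 9, TiCl4 then ionises the tertiary C4–Cl bond, the C4 cation is captured by the γ-carbon C5, and loss of the silyl group as the silyl chloride returns the conjugated enone. The closest known reaction type is the Lewis-acid-mediated SN1 α-tert-alkylation of silyl enol ethers with tertiary chlorides, together with the γ-selective alkylation of silyl dienol ethers by SN1 electrophiles (vinylogous Mukaiyama-type reactivity), here run intramolecularly. Ring A closes in a 6-(enol-exo) mode through a chair-like transition state: C4–C5 is the only bond formed and the nucleophilic C5=C6 π-bond lies outside the new ring. The one new stereocentre, C5, is not controlled and need not be, because step 5 makes C5 trigonal again and step 6 sets it; C9 and C10 are untouched. The step needs γ- over α-attack (attack through C7 would need an eight-membered ring), capture of the cation over proton loss (favoured by the nucleophilic silyl dienol ether, the six-membered transition state and −78 °C), and no carbonyl-initiated attack of the alkene on the enone, which is excluded because the alkene is masked as the chloride and the enone as its silyl dienol ether before the Lewis acid is added.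

Step 5
Reactants: 10 methyl 2-[(1R,8aS)-5,5,8a-trimethyl-2-oxo-1,2,4a,5,6,7,8,8a-octahydronaphthalen-1-yl]acetate
Product: 11 methyl 2-[(1R,8aR)-2,2-ethylenedioxy-5,5,8a-trimethyl-1,2,3,5,6,7,8,8a-octahydronaphthalen-1-yl]acetate
Conditions: ethane-1,2-diol, p-TsOH (cat.), benzene, reflux, Dean–Stark trap
Reagents that add atoms: ethane-1,2-diol, OCCO
Why: Acid-catalysed ketalisation of a conjugated enone proceeds through the linear dienol ether and protonation at C7, so the double bond leaves conjugation and settles as the trisubstituted C5=C6 alkene (the behaviour of steroidal 4-en-3-ones), which erases C5 and lets both epimers of 10 converge.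

Step 6
Reactants: 11 methyl 2-[(1R,8aR)-2,2-ethylenedioxy-5,5,8a-trimethyl-1,2,3,5,6,7,8,8a-octahydronaphthalen-1-yl]acetate
Product: 13 (5α,6α,9β,10β)-8,8-ethylenedioxy-9-(2-hydroxyethyl)-4,4,10-trimethyldecalin-6-ol, via C6 alkylborane 12 (not isolated)
Conditions: BH3·THF, THF, 0 to 25 °C; LiBH4, 40 °C; then NaOH, H2O2, H2O, 0 to 25 °C
Reagents that add atoms: hydrogen peroxide, OO
Why: Hydroboration–oxidation adds H and OH syn across C5=C6 from the α-face (the β-face is blocked by the axial C10 methyl and the β-methyl on C4) with boron on the less substituted C6, so C5 (H α, trans ring fusion) and C6 (OH α) are set together with retention in the oxidation, and LiBH4 completes the reduction of the methyl ester to the primary alcohol without touching the ketal.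

Step 7
Reactants: 13 (5α,6α,9β,10β)-8,8-ethylenedioxy-9-(2-hydroxyethyl)-4,4,10-trimethyldecalin-6-ol
Product: 14 (5α,6α,9β,10β)-9-(2-bromoethyl)-8,8-ethylenedioxy-4,4,10-trimethyldecalin-6-ol
Conditions: CBr4, PPh3, CH2Cl2, 0 °C
Reagents that add atoms: carbon tetrabromide, BrC(Br)(Br)Br
Why: The Appel bromination (SN2 displacement of the alkoxyphosphonium by bromide) is selective for the unhindered primary alcohol over the secondary C6 alcohol, which is flanked by the C4 and C10 quaternary carbons; no stereocentre is touched.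

Step 8
Reactants: 14 (5α,6α,9β,10β)-9-(2-bromoethyl)-8,8-ethylenedioxy-4,4,10-trimethyldecalin-6-ol; 15 (R)-2-methylbutanoic acid
Product: 16 (5α,6α,9β,10β)-9-(2-bromoethyl)-8,8-ethylenedioxy-4,4,10-trimethyldecalin-6-yl (R)-2-methylbutanoate
Conditions: N,N'-diisopropylcarbodiimide (DIC), DMAP, CH2Cl2, 25 °C
Reagents that add atoms: none
Why: Steglich esterification through the acylpyridinium ion acylates the remaining secondary alcohol with retention at C6 and without enolisation of the α-branched acid, so the (R) centre of the ester is brought in unchanged.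

Step 9
Reactants: 16 (5α,6α,9β,10β)-9-(2-bromoethyl)-8,8-ethylenedioxy-4,4,10-trimethyldecalin-6-yl (R)-2-methylbutanoate
Product: 17 (5α,6α,9β,10β)-9-(2-bromoethyl)-4,4,10-trimethyl-8-oxodecalin-6-yl (R)-2-methylbutanoate
Conditions: 2 M HCl, THF, 35 °C
Reagents that add atoms: water, O
Why: Acid hydrolysis of the dioxolane frees the C8 ketone, and under the same acid C9 equilibrates through the C8=C9 enol, where protonation anti to the axial C10 methyl and the equatorial preference of the side chain in the trans-decalone are both expected to favour the 9β epimer (side chain cis to the C10 methyl).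

Step 10
Reactants: 17 (5α,6α,9β,10β)-9-(2-bromoethyl)-4,4,10-trimethyl-8-oxodecalin-6-yl (R)-2-methylbutanoate
Product: 18 (5α,6α,9β,10β)-9-(2-bromoethyl)-4,4,10-trimethyl-8-(trifluoromethylsulfonyloxy)-Δ7-octalin-6-yl (R)-2-methylbutanoate
Conditions: KN(SiMe3)2 added to 17 and N-(5-chloropyridin-2-yl)bis(trifluoromethanesulfonimide), THF, −78 °C
Reagents that add atoms: N-(5-chloropyridin-2-yl)-1,1,1-trifluoro-N-(trifluoromethylsulfonyl)methanesulfonamide, O=S(=O)(N(c1ccc(Cl)cn1)S(=O)(=O)C(F)(F)F)C(F)(F)F
Why: Kinetic deprotonation with the bulky amide takes the C7 methylene proton instead of the hindered C9 methine and the enolate is O-triflated in situ (enol triflate formation), while β-elimination should be slow because the 6α-acyloxy group is pseudo-equatorial and lies near the nodal plane of the enolate π-system; C9 keeps its configuration.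

Step 11
Reactants: 18 (5α,6α,9β,10β)-9-(2-bromoethyl)-4,4,10-trimethyl-8-(trifluoromethylsulfonyloxy)-Δ7-octalin-6-yl (R)-2-methylbutanoate
Product: 19 4-methoxybenzyl (5α,6α,9β,10β)-9-(2-bromoethyl)-6-[(R)-2-methylbutanoyloxy]-4,4,10-trimethyl-Δ7-octalin-8-carboxylate
Conditions: Pd(OAc)2, dppf, CO (1 atm), 4-methoxybenzyl alcohol, iPr2NEt, DMF, 45 °C
Reagents that add atoms: carbon monoxide, [C-]#[O+]; 4-methoxybenzyl alcohol, COc1ccc(CO)cc1
Why: Palladium-catalysed alkoxycarbonylation of the enol triflate (oxidative addition, CO insertion, alcoholysis of the acylpalladium) installs C17 on C8 with the C7=C8 bond fixed, and the primary alkyl bromide and the hindered allylic ester should not react with the palladium–dppf catalyst under these mild conditions.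

Step 12
Reactants: 19 4-methoxybenzyl (5α,6α,9β,10β)-9-(2-bromoethyl)-6-[(R)-2-methylbutanoyloxy]-4,4,10-trimethyl-Δ7-octalin-8-carboxylate; 20 3-bromofuran-2(5H)-one
Product: 22 4-methoxybenzyl (5α,6α,9β,10β)-6-[(R)-2-methylbutanoyloxy]-4,4,10-trimethyl-9-[2-(2-oxo-2,5-dihydrofuran-3-yl)ethyl]-Δ7-octalin-8-carboxylate, via alkylzinc bromide 21 (not isolated)
Conditions: Zn dust, LiCl, THF, 50 °C; then 20, Pd(OAc)2, SPhos, THF, 25 to 40 °C
Reagents that add atoms: none
Why: Negishi coupling, in which LiCl-assisted zinc insertion into the primary C–Br bond gives an ester-tolerant alkylzinc that couples at sp2 carbon with the α-bromobutenolide while the biarylphosphine suppresses β-hydride elimination, attaches the intact butenolide ring through the C12–C13 bond without affecting any stereocentre.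

Step 13
Reactants: 22 4-methoxybenzyl (5α,6α,9β,10β)-6-[(R)-2-methylbutanoyloxy]-4,4,10-trimethyl-9-[2-(2-oxo-2,5-dihydrofuran-3-yl)ethyl]-Δ7-octalin-8-carboxylate
Product: 23 (5α,6α,9β,10β)-6-[(R)-2-methylbutanoyloxy]-4,4,10-trimethyl-9-[2-(2-oxo-2,5-dihydrofuran-3-yl)ethyl]-Δ7-octalin-8-carboxylic acid (CNP0150853.1)
Conditions: CF3CO2H, anisole, CH2Cl2, 0 °C
Reagents that add atoms: none
Why: Acidolysis of the 4-methoxybenzyl ester (anisole traps the benzyl cation) frees the C17 acid, while the C6 ester, being allylic to an electron-poor alkene, and the butenolide should be stable to cold trifluoroacetic acid.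

## Compound list

1 | 3-methylcyclohex-2-en-1-one | CC1=CC(=O)CCC1 | starting material
2 | 5-bromo-2-methylpent-2-ene | CC(C)=CCCBr | starting material
3 | methyl bromoacetate | COC(=O)CBr | starting material
4 | (4-methylpent-3-en-1-yl)magnesium bromide | CC(C)=CCC[Mg]Br | intermediate (not isolated)
5 | bromomagnesium (3R)-3-methyl-3-(4-methylpent-3-en-1-yl)cyclohex-1-en-1-olate | Br[Mg]OC1=C[C@@](C)(CCC=C(C)C)CCC1 | intermediate (not isolated)
6 | methyl 2-[(1R,2R)-2-methyl-2-(4-methylpent-3-en-1-yl)-6-oxocyclohexyl]acetate | O=C1[C@H](CC(=O)OC)[C@@](C)(CCC=C(C)C)CCC1 | intermediate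
7 | methyl 2-[(1R,6S)-6-methyl-6-(4-methylpent-3-en-1-yl)-2-oxocyclohex-3-en-1-yl]acetate | O=C1[C@H](CC(=O)OC)[C@@](C)(CCC=C(C)C)CC=C1 | intermediate
8 | methyl 2-[(1R,6S)-6-(4-chloro-4-methylpentyl)-6-methyl-2-oxocyclohex-3-en-1-yl]acetate | O=C1[C@H](CC(=O)OC)[C@@](C)(CCCC(C)(C)Cl)CC=C1 | intermediate
9 | methyl 2-[2-(tert-butyldimethylsilyloxy)-6-(4-chloro-4-methylpentyl)-6-methylcyclohexa-2,4-dien-1-yl]acetate (C9 and C10 as in 8) | CC(C)(C)[Si](C)(C)OC1=CC=C[C@](C)(CCCC(C)(C)Cl)[C@H]1CC(=O)OC | intermediate (not isolated)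
10 | methyl 2-[(1R,8aS)-5,5,8a-trimethyl-2-oxo-1,2,4a,5,6,7,8,8a-octahydronaphthalen-1-yl]acetate (ring A closed; C5 = C4a left undefined, both epimers) | O=C1C=CC2C(C)(C)CCC[C@]2(C)[C@H]1CC(=O)OC | intermediate
11 | methyl 2-[(1R,8aR)-2,2-ethylenedioxy-5,5,8a-trimethyl-1,2,3,5,6,7,8,8a-octahydronaphthalen-1-yl]acetate (C5=C6 alkene, C8 dioxolane) | O1CCOC13CC=C2C(C)(C)CCC[C@]2(C)[C@H]3CC(=O)OC | intermediate
12 | (5α,6α,9β,10β)-6-boranyl-8,8-ethylenedioxy-9-(methoxycarbonylmethyl)-4,4,10-trimethyldecalin | B[C@H]1CC2(OCCO2)[C@H](CC(=O)OC)[C@@]3(C)CCCC(C)(C)[C@H]13 | intermediate (not isolated)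
13 | (5α,6α,9β,10β)-8,8-ethylenedioxy-9-(2-hydroxyethyl)-4,4,10-trimethyldecalin-6-ol | O[C@H]1CC2(OCCO2)[C@H](CCO)[C@@]3(C)CCCC(C)(C)[C@H]13 | intermediate
14 | (5α,6α,9β,10β)-9-(2-bromoethyl)-8,8-ethylenedioxy-4,4,10-trimethyldecalin-6-ol | O[C@H]1CC2(OCCO2)[C@H](CCBr)[C@@]3(C)CCCC(C)(C)[C@H]13 | intermediate
15 | (R)-2-methylbutanoic acid | CC[C@@H](C)C(=O)O | starting material
16 | (5α,6α,9β,10β)-9-(2-bromoethyl)-8,8-ethylenedioxy-4,4,10-trimethyldecalin-6-yl (R)-2-methylbutanoate | CC[C@@H](C)C(=O)O[C@H]1CC2(OCCO2)[C@H](CCBr)[C@@]3(C)CCCC(C)(C)[C@H]13 | intermediate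
17 | (5α,6α,9β,10β)-9-(2-bromoethyl)-4,4,10-trimethyl-8-oxodecalin-6-yl (R)-2-methylbutanoate | CC[C@@H](C)C(=O)O[C@H]1CC(=O)[C@H](CCBr)[C@@]2(C)CCCC(C)(C)[C@H]12 | intermediate
18 | (5α,6α,9β,10β)-9-(2-bromoethyl)-4,4,10-trimethyl-8-(trifluoromethylsulfonyloxy)-Δ7-octalin-6-yl (R)-2-methylbutanoate | CC[C@@H](C)C(=O)O[C@H]1C=C(OS(=O)(=O)C(F)(F)F)[C@H](CCBr)[C@@]2(C)CCCC(C)(C)[C@H]12 | intermediate
19 | 4-methoxybenzyl (5α,6α,9β,10β)-9-(2-bromoethyl)-6-[(R)-2-methylbutanoyloxy]-4,4,10-trimethyl-Δ7-octalin-8-carboxylate | CC[C@@H](C)C(=O)O[C@H]1C=C(C(=O)OCc3ccc(OC)cc3)[C@H](CCBr)[C@@]2(C)CCCC(C)(C)[C@H]12 | intermediate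
20 | 3-bromofuran-2(5H)-one | O=C1OCC=C1Br | starting material
21 | alkylzinc bromide from 19 (C12–ZnBr) | CC[C@@H](C)C(=O)O[C@H]1C=C(C(=O)OCc3ccc(OC)cc3)[C@H](CC[Zn]Br)[C@@]2(C)CCCC(C)(C)[C@H]12 | intermediate (not isolated)
22 | 4-methoxybenzyl (5α,6α,9β,10β)-6-[(R)-2-methylbutanoyloxy]-4,4,10-trimethyl-9-[2-(2-oxo-2,5-dihydrofuran-3-yl)ethyl]-Δ7-octalin-8-carboxylate | CC[C@@H](C)C(=O)O[C@H]1C=C(C(=O)OCc4ccc(OC)cc4)[C@H](CCC3=CCOC3=O)[C@@]2(C)CCCC(C)(C)[C@H]12 | intermediate
23 | (5α,6α,9β,10β)-6-[(R)-2-methylbutanoyloxy]-4,4,10-trimethyl-9-[2-(2-oxo-2,5-dihydrofuran-3-yl)ethyl]-Δ7-octalin-8-carboxylic acid (CNP0150853.1) | CC[C@@H](C)C(=O)O[C@H]1C=C(C(=O)O)[C@H](CCC2=CCOC2=O)[C@@]2(C)CCCC(C)(C)[C@H]12 | target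

## Step count and risk

Total steps: 13. Longest linear sequence: 13 (from 1; compounds 2, 3, 15 and 20 are purchased).

Steps most likely to fail, with fallbacks:

Step 4 (key step). What may go wrong: the C4 cation may lose a proton instead of being captured (which returns the alkene and protodesilylates 9), silylation may occur toward C9 instead of C5, or capture at the hindered C5 may be slow. The fallback sets out from 7 and comes back at 10, and moves the cyclisation to an epoxide-initiated mode at a higher oxidation level on C3. Compound 7 is epoxidised selectively at the electron-rich trisubstituted alkene (mCPBA, NaHCO3, CH2Cl2, 0 °C) to the epoxy enone F1. Silylation (TBSOTf, Et3N, CH2Cl2, −78 °C) gives the silyl dienol ether F2. MeAlCl2 (CH2Cl2, −78 °C) opens the epoxide at its tertiary carbon and C5 closes ring A, an epoxy-olefin cyclisation terminated by a silyl enol ether, giving the 3-hydroxy bicyclic enone F3. The extra hydroxyl is removed by Barton–McCombie deoxygenation through the phenyl thionocarbonate F4 (PhOC(S)Cl, DMAP, MeCN; then Bu3SnH, AIBN, toluene, 80 °C), which gives 10.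

Step 10. What may go wrong: β-elimination of the C6 carboxylate from the C7 enolate, acyl transfer to the enolate oxygen, or epimerisation of the 2-methylbutanoate. The fallback sets out from 14 and comes back at 19, and carries the C6 oxygen as a silyl ether through the enolate chemistry. Compound 14 is silylated (TBSOTf, 2,6-lutidine, CH2Cl2) to the silyl ether F5. Aqueous HCl in THF removes the dioxolane and gives the ketone F6. KN(SiMe3)2 with the same triflimide at −78 °C gives the enol triflate F7. Carbonylation (Pd(OAc)2, dppf, CO, 4-methoxybenzyl alcohol, iPr2NEt, DMF) gives the ester F8. HF·pyridine in THF gives the allylic alcohol F9, and Steglich esterification with 15 (DIC, DMAP) gives 19.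

Step 5. What may go wrong: incomplete migration of the double bond, which would leave an allylic C6=C7 ketal that still carries the C5 mixture. The fallback sets out from 10 and comes back at 11, and separates deconjugation from ketalisation. The linear dienolate of 10 is formed with KOtBu in t-BuOH and quenched rapidly into aqueous acetic acid; kinetic protonation at C7 gives the β,γ-unsaturated ketone F10. Ketalisation under non-isomerising conditions (1,2-bis(trimethylsilyloxy)ethane, TMSOTf cat., CH2Cl2, −78 °C) then gives 11.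

Further compounds
F1 | step 4 | methyl 2-[(1R,6S)-6-[2-(3,3-dimethyloxiran-2-yl)ethyl]-6-methyl-2-oxocyclohex-3-en-1-yl]acetate (epoxide carbon uncontrolled) | O=C1[C@H](CC(=O)OC)[C@@](C)(CCC2OC2(C)C)CC=C1
F2 | step 4 | methyl 2-[2-(tert-butyldimethylsilyloxy)-6-[2-(3,3-dimethyloxiran-2-yl)ethyl]-6-methylcyclohexa-2,4-dien-1-yl]acetate | CC(C)(C)[Si](C)(C)OC1=CC=C[C@](C)(CCC2OC2(C)C)[C@H]1CC(=O)OC
F3 | step 4 | methyl 2-[(1R,8aS)-6-hydroxy-5,5,8a-trimethyl-2-oxo-1,2,4a,5,6,7,8,8a-octahydronaphthalen-1-yl]acetate (C3 and C5 uncontrolled) | O=C1C=CC2C(C)(C)C(O)CC[C@]2(C)[C@H]1CC(=O)OC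
F4 | step 4 | methyl 2-[(1R,8aS)-5,5,8a-trimethyl-2-oxo-6-(phenoxycarbonothioyloxy)-1,2,4a,5,6,7,8,8a-octahydronaphthalen-1-yl]acetate | O=C1C=CC2C(C)(C)C(OC(=S)Oc3ccccc3)CC[C@]2(C)[C@H]1CC(=O)OC
F5 | step 10 | (5α,6α,9β,10β)-9-(2-bromoethyl)-6-(tert-butyldimethylsilyloxy)-8,8-ethylenedioxy-4,4,10-trimethyldecalin | CC(C)(C)[Si](C)(C)O[C@H]1CC2(OCCO2)[C@H](CCBr)[C@@]3(C)CCCC(C)(C)[C@H]13
F6 | step 10 | (5α,6α,9β,10β)-9-(2-bromoethyl)-6-(tert-butyldimethylsilyloxy)-4,4,10-trimethyldecalin-8-one | CC(C)(C)[Si](C)(C)O[C@H]1CC(=O)[C@H](CCBr)[C@@]2(C)CCCC(C)(C)[C@H]12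
F7 | step 10 | (5α,6α,9β,10β)-9-(2-bromoethyl)-6-(tert-butyldimethylsilyloxy)-4,4,10-trimethyl-Δ7-octalin-8-yl trifluoromethanesulfonate | CC(C)(C)[Si](C)(C)O[C@H]1C=C(OS(=O)(=O)C(F)(F)F)[C@H](CCBr)[C@@]2(C)CCCC(C)(C)[C@H]12
F8 | step 10 | 4-methoxybenzyl (5α,6α,9β,10β)-9-(2-bromoethyl)-6-(tert-butyldimethylsilyloxy)-4,4,10-trimethyl-Δ7-octalin-8-carboxylate | CC(C)(C)[Si](C)(C)O[C@H]1C=C(C(=O)OCc3ccc(OC)cc3)[C@H](CCBr)[C@@]2(C)CCCC(C)(C)[C@H]12
F9 | step 10 | 4-methoxybenzyl (5α,6α,9β,10β)-9-(2-bromoethyl)-6-hydroxy-4,4,10-trimethyl-Δ7-octalin-8-carboxylate | O[C@H]1C=C(C(=O)OCc3ccc(OC)cc3)[C@H](CCBr)[C@@]2(C)CCCC(C)(C)[C@H]12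
F10 | step 5 | methyl 2-[(1R,8aR)-5,5,8a-trimethyl-2-oxo-1,2,3,5,6,7,8,8a-octahydronaphthalen-1-yl]acetate (C5=C6 alkene) | O=C1CC=C2C(C)(C)CCC[C@]2(C)[C@H]1CC(=O)OC
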